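## Retrosynthetic overview

1. The target (36) ⇒ hepta-MOM chalcone 35 by global deprotection ⇒ aryl methyl ketone 33 + aldehyde 34 (Claisen–Schmidt). The acetyl group enters by bromination and Br–Li exchange on the phloroglucinol ring.
2. Side-chain C2′=C3′ (E) ⇒ cross-metathesis of a C1′-vinyl oxane with homoallylic alcohol (S)-6, the same building block that supplies C6.
3. Oxane C2 ⇒ aryllithium addition to δ-lactone 25, then axial silane reduction of the hemiketal (2,6-cis).
4. C3–C1′ bond and both stereocentres ⇒ proposed Ir-catalysed allylic alkylation of the ketene acetal of lactone 19 with cinnamyl carbonate 24 (C3 by substrate, C1′ by ligand).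
5. Lactone 19 is the only ring built and later becomes the oxane ⇒ lactonisation of a δ-hydroxy-β-keto ester made from (S)-6, then enol triflate/Negishi arylation and cis-selective hydrogenation (C4).

Assumption: compounds 26 and 34 are bought as catalogue items, and the ligand antipode written in step 15 is assigned by analogy as the one giving (1′S); if a model run shows the opposite sense, the commercial enantiomer is used.

Target configuration planned for: oxane (2S,3R,4R,6S), all substituents equatorial; C1′ (S); C5′ (S); both alkenes E.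

## Route

**Step 1**
Reactants: 1 methyl 3-(4-hydroxyphenyl)propanoate; 2 chloromethyl methyl ether (MOMCl)
Product: 3 methyl 3-[4-(methoxymethoxy)phenyl]propanoate
Conditions: MOMCl, iPr2NEt, CH2Cl2, 0 °C → rt
Reagents that add atoms: MOMCl (2), COCCl
Why: Phenol O-alkylation (Williamson-type MOM protection); MOM is used for all seven phenols because it survives the organolithium, enolate, Pd, Ir, Ru and KOH steps and can be removed at the end without protic acid.

**Step 2**
Reactants: 3
Product: 4 3-[4-(methoxymethoxy)phenyl]propanal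
Conditions: DIBAL-H (1.1 equiv), CH2Cl2, −78 °C; Rochelle salt
Reagents that add atoms: none
Why: Low-temperature DIBAL partial reduction stops at the aluminium hemiacetal and releases the aldehyde on work-up.

**Step 3**
Reactants: 4; 5 allylmagnesium bromide
Product: 6 (3S)-1-[4-(methoxymethoxy)phenyl]hex-5-en-3-ol
Conditions: (+)-Ipc2BOMe (from (−)-α-pinene), allylMgBr, Et2O, 0 °C → rt; then 4, −78 °C; NaOH, H2O2
Reagents that add atoms: allylmagnesium bromide (5), C=CC[Mg]Br
Why: Brown asymmetric allylboration; the (+)-Ipc2B(allyl) reagent adds through a closed chair transition state to the Re face of the aldehyde and sets the (S)-carbinol that becomes both C6 and C5′.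

**Step 4**
Reactants: 6; 7 tert-butyldimethylsilyl chloride
Product: 8 tert-butyl{[(3S)-1-[4-(methoxymethoxy)phenyl]hex-5-en-3-yl]oxy}dimethylsilane
Conditions: TBSCl, imidazole, DMF, rt
Reagents that add atoms: TBSCl (7), CC(C)(C)[Si](C)(C)Cl
Why: Standard silylation of the secondary alcohol; the stereocentre is not involved.

**Step 5**
Reactants: 8
Product: 10 (3S)-3-[(tert-butyldimethylsilyl)oxy]-5-[4-(methoxymethoxy)phenyl]pentanal
Conditions: OsO4 (2 mol %), NaIO4 (4 equiv), 2,6-lutidine, dioxane/H2O 3:1, rt
Reagents that add atoms: 9 sodium periodate, [Na+].[O-]I(=O)(=O)=O, with catalytic OsO4, O=[Os](=O)(=O)=O (source of the aldehyde oxygen)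
Why: Lemieux–Johnson oxidative cleavage converts the terminal alkene into the aldehyde without exposing the electron-rich arene to ozone; the β-silyloxy stereocentre is untouched.

**Step 6**
Reactants: 10; 11 ethyl diazoacetate
Product: 12 ethyl (5S)-5-[(tert-butyldimethylsilyl)oxy]-7-[4-(methoxymethoxy)phenyl]-3-oxoheptanoate
Conditions: ethyl diazoacetate (1.2 equiv), SnCl2 (10 mol %), CH2Cl2, rt
Reagents that add atoms: ethyl diazoacetate (11), CCOC(=O)C=[N+]=[N-]
Why: Roskamp homologation; Lewis-acid-promoted addition of the diazoester to the aldehyde, 1,2-hydride shift and loss of N2 give the β-keto ester under near-neutral conditions.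

**Step 7**
Reactants: 12
Product: 13 (6S)-6-{2-[4-(methoxymethoxy)phenyl]ethyl}oxane-2,4-dione (exists as the 4-hydroxy-5,6-dihydro-2H-pyran-2-one enol)
Conditions: TBAF, THF, 0 °C → rt; then K2CO3, MeOH, rt; acidify to pH 3 (citric acid)
Reagents that add atoms: none
Why: Desilylation frees the δ-hydroxyl, which lactonises onto the ethyl ester (intramolecular acyl substitution); this forms the only ring of the route with C6 already (S).

**Step 8**
Reactants: 13; 14 trifluoromethanesulfonic anhydride
Product: 15 (6S)-6-{2-[4-(methoxymethoxy)phenyl]ethyl}-2-oxo-5,6-dihydro-2H-pyran-4-yl trifluoromethanesulfonate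
Conditions: Tf2O, Et3N, CH2Cl2, −78 °C
Reagents that add atoms: Tf2O (14), O=S(=O)(OS(=O)(=O)C(F)(F)F)C(F)(F)F
Why: O-sulfonylation of the cyclic β-keto lactone enol gives the enol triflate needed for cross-coupling at C4.

**Step 9**
Reactants: 16 5-methoxybenzene-1,3-diol (5-methoxyresorcinol); 2 MOMCl
Product: 17 1-methoxy-3,5-bis(methoxymethoxy)benzene
Conditions: MOMCl (2.5 equiv), iPr2NEt, CH2Cl2, 0 °C → rt
Reagents that add atoms: MOMCl (2), COCCl
Why: Double phenol MOM protection; the two OMOM groups later direct metalation to the carbon between them.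

**Step 10**
Reactants: 15; 17
Product: 18 (6S)-4-[4-methoxy-2,6-bis(methoxymethoxy)phenyl]-6-{2-[4-(methoxymethoxy)phenyl]ethyl}-5,6-dihydro-2H-pyran-2-one
Conditions: 17 (1.3 equiv), n-BuLi, THF, 0 °C; ZnCl2, 0 °C → rt; then 15, Pd2(dba)3 (2.5 mol %), SPhos (10 mol %), THF, rt → 45 °C
Reagents that add atoms: none beyond arene 17, COCOc1cc(OC)cc(OCOC)c1
Why: Directed ortho-metalation between the two cooperating OMOM groups, transmetalation to zinc and Negishi coupling with the vinyl triflate (SPhos tolerates the di-ortho-substituted arylzinc) form the C4–aryl bond and avoid the protodeboronation typical of the corresponding boronic acid.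

**Step 11**
Reactants: 18
Product: 19 (4R,6S)-4-[4-methoxy-2,6-bis(methoxymethoxy)phenyl]-6-{2-[4-(methoxymethoxy)phenyl]ethyl}oxan-2-one (4,6-cis)
Conditions: H2 (3 atm), 10% Pd/C, EtOAc, rt
Reagents that add atoms: none
Why: Heterogeneous hydrogenation of a 4,6-disubstituted 5,6-dihydropyranone delivers H2 to the alkene face opposite the pseudo-equatorial C6 side chain, so the aryl group ends up cis to it and C4 is set (R), diequatorial.

**Step 12**
Reactants: 20 methyl (E)-3-(4-hydroxyphenyl)prop-2-enoate; 2 MOMCl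
Product: 21 methyl (E)-3-[4-(methoxymethoxy)phenyl]prop-2-enoate
Conditions: MOMCl, iPr2NEt, CH2Cl2, 0 °C → rt
Reagents that add atoms: MOMCl (2), COCCl
Why: Phenol MOM protection as in step 1.

**Step 13**
Reactants: 21
Product: 22 (E)-3-[4-(methoxymethoxy)phenyl]prop-2-en-1-ol
Conditions: DIBAL-H (2.2 equiv), CH2Cl2, −78 → 0 °C
Reagents that add atoms: none
Why: DIBAL 1,2-reduction of the enoate gives the allylic alcohol with the E-alkene intact.

**Step 14**
Reactants: 22; 23 methyl chloroformate
Product: 24 (E)-3-[4-(methoxymethoxy)phenyl]prop-2-en-1-yl methyl carbonate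
Conditions: ClCO2Me, pyridine, CH2Cl2, 0 °C
Reagents that add atoms: methyl chloroformate (23), COC(=O)Cl
Why: O-acylation gives the linear allylic carbonate, the standard electrophile for Ir-catalysed allylic substitution.

**Step 15 (proposed new transformation)**
Reactants: 19; 24
Product: 25 (3R,4R,6S)-4-[4-methoxy-2,6-bis(methoxymethoxy)phenyl]-6-{2-[4-(methoxymethoxy)phenyl]ethyl}-3-{(1S)-1-[4-(methoxymethoxy)phenyl]prop-2-en-1-yl}oxan-2-one
Conditions: (i) LiHMDS, TMSCl, THF, −78 → 0 °C, concentrate (TMS ketene acetal used crude); (ii) 24 (1.5 equiv), [Ir(cod)Cl]2 (4 mol %), (Ra,R,R)-BINOL bis(1-phenylethyl)amine phosphoramidite (8 mol %, pre-activated with n-PrNH2), ZnF2 (1.5 equiv), CsF (0.4 equiv), DME, 50 °C; (iii) DBU (cat.), CH2Cl2, rt if C3 dr < 10:1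
Reagents that add atoms: none beyond carbonate 24, COCOc1ccc(/C=C/COC(=O)OC)cc1
Why: Proposed new method: Ir-catalysed branched-selective allylic alkylation with the silyl ketene acetal of an unstabilised, β-stereogenic δ-lactone as nucleophile. The cyclometalated Ir–phosphoramidite ionises 24 to an η3-cinnamyl Ir(III) complex, and fluoride/methoxide unmasks the ring-locked (single-geometry) enolate, which attacks the aryl-bearing allyl terminus outer-sphere. C1′ (S) is therefore set by the ligand, and C3 (R) by attack anti to the equatorial C4 aryl group (3,4-trans). A minor C3 epimer can be equilibrated to the all-equatorial lactone because C3–H is acidic, whereas C1′ is not epimerisable. The closest known reactions are Ir/phosphoramidite allylations of ketone silyl enol ethers, cyclic ketone enolates and acyclic ester silyl ketene acetals under fluoride activation. A saturated lactone ketene acetal, with the nucleophile face under substrate control and the allyl face under catalyst control to give a vicinal tertiary/tertiary pair, has not been demonstrated.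

**Step 16**
Reactants: 25; 26 1-bromo-4-(methoxymethoxy)benzene
Product: 27 (3R,4R,6S)-2-hydroxy-2-[4-(methoxymethoxy)phenyl]-4-[4-methoxy-2,6-bis(methoxymethoxy)phenyl]-6-{2-[4-(methoxymethoxy)phenyl]ethyl}-3-{(1S)-1-[4-(methoxymethoxy)phenyl]prop-2-en-1-yl}oxane (hemiketal, C2 mixture in equilibrium with the open δ-hydroxy ketone; used crude)
Conditions: 26 (2.5 equiv), n-BuLi, THF, −78 °C; anhydrous CeCl3, −78 °C; then 25, −78 °C; sat. NH4Cl
Reagents that add atoms: none beyond aryl bromide 26, COCOc1ccc(Br)cc1
Why: 1,2-Addition of the aryl organocerium (which suppresses C3 enolisation) to the lactone carbonyl gives a tetrahedral alkoxide that does not over-add (C-aryl-glycoside-type lactone arylation); C3 can only relax to the favoured trans isomer.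

**Step 17**
Reactants: 27
Product: 28 (2S,3R,4R,6S)-4-[4-methoxy-2,6-bis(methoxymethoxy)phenyl]-2-[4-(methoxymethoxy)phenyl]-6-{2-[4-(methoxymethoxy)phenyl]ethyl}-3-{(1S)-1-[4-(methoxymethoxy)phenyl]prop-2-en-1-yl}oxane
Conditions: Et3SiH (6 equiv), BF3·OEt2 (2 equiv), CH2Cl2/MeCN 1:1, −78 → −40 °C; Et3N quench
Reagents that add atoms: none
Why: Reductive deoxygenation of the hemiketal; ionisation to the 2-aryl oxocarbenium ion and axial hydride delivery through a chair-like transition state with the C3, C4 and C6 groups equatorial set C2 (S) with the aryl equatorial (2,6-cis), and the tertiary benzylic hemiketal ionises far faster than the MOM acetals at this temperature.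

**Step 18**
Reactants: 28; 29 N-bromosuccinimide
Product: 30 (2S,3R,4R,6S)-4-[3-bromo-4-methoxy-2,6-bis(methoxymethoxy)phenyl]-2-[4-(methoxymethoxy)phenyl]-6-{2-[4-(methoxymethoxy)phenyl]ethyl}-3-{(1S)-1-[4-(methoxymethoxy)phenyl]prop-2-en-1-yl}oxane
Conditions: NBS (1.0 equiv), MeCN, −40 → −20 °C, dark
Reagents that add atoms: NBS (29), O=C1CCC(=O)N1Br
Why: Electrophilic aromatic bromination; the trialkoxy ring is far more nucleophilic than the 4-alkoxyphenyl rings or the vinyl group, and its two free positions are equivalent, so a single bromide forms.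

**Step 19**
Reactants: 30; 31 N-methoxy-N-methylacetamide
Product: 32 1-{3-[(2S,3R,4R,6S)-2-[4-(methoxymethoxy)phenyl]-6-{2-[4-(methoxymethoxy)phenyl]ethyl}-3-{(1S)-1-[4-(methoxymethoxy)phenyl]prop-2-en-1-yl}oxan-4-yl]-6-methoxy-2,4-bis(methoxymethoxy)phenyl}ethan-1-one
Conditions: n-BuLi (1.1 equiv), THF, −78 °C, 10 min; then 31 (3 equiv), −78 → 0 °C
Reagents that add atoms: N-methoxy-N-methylacetamide (31), CON(C)C(C)=O
Why: Bromine–lithium exchange gives a chelate-stabilised 2,6-dialkoxyaryllithium that is acylated once by the Weinreb amide (stable tetrahedral chelate); the substrate has no acidic or electrophilic group at −78 °C.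

**Step 20**
Reactants: 32; 6
Product: 33 1-{3-[(2S,3R,4R,6S)-3-{(1S,2E,5S)-5-hydroxy-1,7-bis[4-(methoxymethoxy)phenyl]hept-2-en-1-yl}-2-[4-(methoxymethoxy)phenyl]-6-{2-[4-(methoxymethoxy)phenyl]ethyl}oxan-4-yl]-6-methoxy-2,4-bis(methoxymethoxy)phenyl}ethan-1-one
Conditions: 6 (3 equiv), Hoveyda–Grubbs II (10 mol %, two portions), 1,4-benzoquinone (10 mol %), CH2Cl2, 40 °C
Reagents that add atoms: none beyond alcohol 6, C=CC[C@@H](O)CCc1ccc(OCOC)cc1
Why: Olefin cross-metathesis between the hindered allylically branched vinyl group (which does not homodimerise) and the reactive homoallylic alcohol gives the thermodynamic E-alkene. Benzoquinone suppresses Ru–H isomerisation that would erase C1′, and C5′ (S) arrives preset in 6.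

**Step 21**
Reactants: 33; 34 4-(methoxymethoxy)benzaldehyde
Product: 35 (E)-1-{3-[(2S,3R,4R,6S)-3-{(1S,2E,5S)-5-hydroxy-1,7-bis[4-(methoxymethoxy)phenyl]hept-2-en-1-yl}-2-[4-(methoxymethoxy)phenyl]-6-{2-[4-(methoxymethoxy)phenyl]ethyl}oxan-4-yl]-6-methoxy-2,4-bis(methoxymethoxy)phenyl}-3-[4-(methoxymethoxy)phenyl]prop-2-en-1-one
Conditions: 34 (1.5 equiv), KOH (50% aq.), EtOH, rt, 24 h
Reagents that add atoms: none beyond aldehyde 34, COCOc1ccc(C=O)cc1
Why: Claisen–Schmidt aldol condensation with E1cB dehydration gives the E-chalcone; the fully O-protected ketone cannot cyclise to a flavanone, and nothing else in 33 is base-sensitive.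

**Step 22**
Reactants: 35
Product: 36 target
Conditions: TMSOTf (16 equiv), 2,2′-bipyridyl (24 equiv), CH2Cl2, 0 °C → rt; then H2O/THF, rt; reverse-phase HPLC
Reagents that add atoms: none
Why: Silyl triflate/bipyridyl activation converts each aryl MOM acetal into an aryl silyl ether that hydrolyses on aqueous work-up (the alcohol TMS ether also hydrolyses). This avoids protic acid, which could open the 2-aryl oxane or isomerise it to a chroman, and avoids base, which cyclises the 2′-hydroxychalcone to a flavanone.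

## Compound list

1 | methyl 3-(4-hydroxyphenyl)propanoate | COC(=O)CCc1ccc(O)cc1 | starting material
2 | chloromethyl methyl ether | COCCl | starting material (reagent)
3 | methyl 3-[4-(methoxymethoxy)phenyl]propanoate | COCOc1ccc(CCC(=O)OC)cc1 | intermediate
4 | 3-[4-(methoxymethoxy)phenyl]propanal | COCOc1ccc(CCC=O)cc1 | intermediate
5 | allylmagnesium bromide | C=CC[Mg]Br | starting material (reagent)
6 | (3S)-1-[4-(methoxymethoxy)phenyl]hex-5-en-3-ol | C=CC[C@@H](O)CCc1ccc(OCOC)cc1 | intermediate
7 | tert-butyldimethylsilyl chloride | CC(C)(C)[Si](C)(C)Cl | starting material (reagent)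
8 | TBS ether of 6 | C=CC[C@@H](O[Si](C)(C)C(C)(C)C)CCc1ccc(OCOC)cc1 | intermediate
9 | sodium periodate (with cat. OsO4) | [Na+].[O-]I(=O)(=O)=O | starting material (reagent)
10 | (3S)-3-[(tert-butyldimethylsilyl)oxy]-5-[4-(methoxymethoxy)phenyl]pentanal | O=CC[C@@H](O[Si](C)(C)C(C)(C)C)CCc1ccc(OCOC)cc1 | intermediate
11 | ethyl diazoacetate | CCOC(=O)C=[N+]=[N-] | starting material (reagent)
12 | ethyl (5S)-5-[(tert-butyldimethylsilyl)oxy]-7-[4-(methoxymethoxy)phenyl]-3-oxoheptanoate | CCOC(=O)CC(=O)C[C@@H](O[Si](C)(C)C(C)(C)C)CCc1ccc(OCOC)cc1 | intermediate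
13 | (6S)-6-{2-[4-(methoxymethoxy)phenyl]ethyl}oxane-2,4-dione | O=C1CC(=O)C[C@H](CCc2ccc(OCOC)cc2)O1 | intermediate
14 | trifluoromethanesulfonic anhydride | O=S(=O)(OS(=O)(=O)C(F)(F)F)C(F)(F)F | starting material (reagent)
15 | (6S)-6-{2-[4-(methoxymethoxy)phenyl]ethyl}-2-oxo-5,6-dihydro-2H-pyran-4-yl triflate | O=C1C=C(OS(=O)(=O)C(F)(F)F)C[C@H](CCc2ccc(OCOC)cc2)O1 | intermediate
16 | 5-methoxybenzene-1,3-diol | COc1cc(O)cc(O)c1 | starting material
17 | 1-methoxy-3,5-bis(methoxymethoxy)benzene | COCOc1cc(OC)cc(OCOC)c1 | intermediate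
18 | (6S)-4-[4-methoxy-2,6-bis(methoxymethoxy)phenyl]-6-{2-[4-(methoxymethoxy)phenyl]ethyl}-5,6-dihydro-2H-pyran-2-one | O=C1C=C(c2c(OCOC)cc(OC)cc2OCOC)C[C@H](CCc3ccc(OCOC)cc3)O1 | intermediate
19 | (4R,6S)-4-[4-methoxy-2,6-bis(methoxymethoxy)phenyl]-6-{2-[4-(methoxymethoxy)phenyl]ethyl}oxan-2-one | COc1cc(OCOC)c([C@@H]2C[C@H](CCc3ccc(OCOC)cc3)OC(=O)C2)c(OCOC)c1 | intermediate
20 | methyl (E)-3-(4-hydroxyphenyl)prop-2-enoate | COC(=O)/C=C/c1ccc(O)cc1 | starting material
21 | methyl (E)-3-[4-(methoxymethoxy)phenyl]prop-2-enoate | COCOc1ccc(/C=C/C(=O)OC)cc1 | intermediate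
22 | (E)-3-[4-(methoxymethoxy)phenyl]prop-2-en-1-ol | COCOc1ccc(/C=C/CO)cc1 | intermediate
23 | methyl chloroformate | COC(=O)Cl | starting material (reagent)
24 | (E)-3-[4-(methoxymethoxy)phenyl]prop-2-en-1-yl methyl carbonate | COCOc1ccc(/C=C/COC(=O)OC)cc1 | intermediate
25 | (3R,4R,6S)-3-[(1S)-1-arylallyl] lactone (full name in step 15) | COc1cc(OCOC)c([C@@H]2C[C@H](CCc3ccc(OCOC)cc3)OC(=O)[C@H]2[C@H](C=C)c2ccc(OCOC)cc2)c(OCOC)c1 | intermediate
26 | 1-bromo-4-(methoxymethoxy)benzene | COCOc1ccc(Br)cc1 | starting material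
27 | 2-aryl hemiketal of 25 (C2 mixture) | COc1cc(OCOC)c([C@@H]2C[C@H](CCc3ccc(OCOC)cc3)OC(O)(c3ccc(OCOC)cc3)[C@H]2[C@H](C=C)c2ccc(OCOC)cc2)c(OCOC)c1 | intermediate
28 | (2S,3R,4R,6S)-tetrasubstituted oxane with (1S)-1-arylallyl at C3 (full name in step 17) | COc1cc(OCOC)c([C@@H]2C[C@H](CCc3ccc(OCOC)cc3)O[C@H](c3ccc(OCOC)cc3)[C@H]2[C@H](C=C)c2ccc(OCOC)cc2)c(OCOC)c1 | intermediate
29 | N-bromosuccinimide | O=C1CCC(=O)N1Br | starting material (reagent)
30 | aryl bromide of 28 (full name in step 18) | COc1cc(OCOC)c([C@@H]2C[C@H](CCc3ccc(OCOC)cc3)O[C@H](c3ccc(OCOC)cc3)[C@H]2[C@H](C=C)c2ccc(OCOC)cc2)c(OCOC)c1Br | intermediate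
31 | N-methoxy-N-methylacetamide | CON(C)C(C)=O | starting material (reagent)
32 | aryl methyl ketone (full name in step 19) | COc1cc(OCOC)c([C@@H]2C[C@H](CCc3ccc(OCOC)cc3)O[C@H](c3ccc(OCOC)cc3)[C@H]2[C@H](C=C)c2ccc(OCOC)cc2)c(OCOC)c1C(C)=O | intermediate
33 | cross-metathesis product with (1S,2E,5S) side chain (full name in step 20) | COc1cc(OCOC)c([C@@H]2C[C@H](CCc3ccc(OCOC)cc3)O[C@H](c3ccc(OCOC)cc3)[C@H]2[C@H](/C=C/C[C@@H](O)CCc2ccc(OCOC)cc2)c2ccc(OCOC)cc2)c(OCOC)c1C(C)=O | intermediate
34 | 4-(methoxymethoxy)benzaldehyde | COCOc1ccc(C=O)cc1 | starting material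
35 | hepta-MOM derivative of the target (full name in step 21) | COc1cc(OCOC)c([C@@H]2C[C@H](CCc3ccc(OCOC)cc3)O[C@H](c3ccc(OCOC)cc3)[C@H]2[C@H](/C=C/C[C@@H](O)CCc2ccc(OCOC)cc2)c2ccc(OCOC)cc2)c(OCOC)c1C(=O)/C=C/c1ccc(OCOC)cc1 | intermediate
36 | target | COc1cc(O)c([C@@H]2C[C@H](CCc3ccc(O)cc3)O[C@H](c3ccc(O)cc3)[C@H]2[C@H](/C=C/C[C@@H](O)CCc2ccc(O)cc2)c2ccc(O)cc2)c(O)c1C(=O)/C=C/c1ccc(O)cc1 | target

## Summary

Total steps: 22.
Longest linear sequence: 18 steps (1–8, 10, 11, 15–22).

Steps most likely to fail, each with a fallback that changes the approach: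

1. **Step 15 (proposed Ir-catalysed lactone allylation).** Risks are low reactivity of the hindered nucleophile, branched/linear erosion with the electron-rich cinnamyl unit, and the unverified sense of induction. Fallback (known chemistry): Ireland–Claisen rearrangement. Open 19 to its O-silylated seco-acid and esterify it with the enantiopure (E)-allylic alcohol ArCH=CH–CH(OH)–CH2–CH(OTBS)–CH2CH2Ar (Ar = 4-MOMO-phenyl; made from aldehyde 10 by alkenyl addition, oxidation and CBS reduction). The chair [3,3] shift of the silyl ketene acetal sets C3 and C1′ by 1,3-chirality transfer and installs the complete E side chain. Desilylation and relactonisation rejoin the route at step 16, with step 20 no longer needed.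

2. **Step 20 (cross-metathesis at the hindered C1′ vinyl group).** Risks are low conversion and alkene migration. Fallback: Lemieux–Johnson cleavage of the vinyl group to the C1′ aldehyde, then Takai–Utimoto CrCl2 alkylidenation with the gem-diiodide prepared from aldehyde 10. This is non-basic, so the α-aryl stereocentre survives, and it is E-selective; fluoride then frees C5′–OH.

3. **Steps 16–17 (aryl addition to the α-branched lactone and reductive etherification).** Risks are enolisation instead of addition and MOM loss under BF3. Fallback: DIBAL reduction of 25 to the lactol, acetylation, and Lewis-acid C-arylation of the derived oxocarbenium ion with the arylzinc from 26. Mild acid equilibration of the 2-(4-alkoxyphenyl) oxane then gives the thermodynamic all-equatorial 2,6-cis isomer (oxocarbenium C-glycosylation logic in place of carbonyl addition/reduction).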